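**Strategy.** Ring A is the 2,3-disubstituted indole, ring B the indol-3-yl group, C1'–C3' the propanediol chain from the diaryl methine outward. The two CH2OH carbons (end of the hydroxyethyl chain on C3 of ring A, and C3') are treated as the two halves of one cleaved alkene, which places C3, C2, C1' and C2' in a cyclohepta[b]indole. A phosphoric-acid-catalysed (4+3) annulation of the cation from a racemic (indol-2-yl)(N-tosylindol-3-yl)methanol with an (E)-1-silyloxybutadiene forms C3–CH2 and C1'–C2', closes that ring and sets both stereocentres in one operation; alkene cleavage with borohydride work-up then frees both primary alcohols.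

Key step: step 4

Assumption: the sense of induction of the chiral phosphoric acid cannot be derived with confidence, so step 4 would use whichever enantiomer of TRIP gives the drawn configuration.

**Step 1**
Reactants: 1 1H-indole-3-carbaldehyde
Product: 2 1-tosyl-1H-indole-3-carbaldehyde
Conditions: TsCl, Et3N, DMAP (cat.), CH2Cl2, 0 °C to rt
Reagents that add atoms: p-toluenesulfonyl chloride, Cc1ccc(cc1)S(Cl)(=O)=O
Why: N-Sulfonylation of the indole nitrogen (DMAP-catalysed sulfonyl transfer) is fast because the 3-formyl group acidifies N–H, and the tosyl group is installed now because it later keeps ring B from donating into the cation or reacting at its own C2.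

**Step 2**
Reactants: 3 1H-indole; 2 1-tosyl-1H-indole-3-carbaldehyde
Product: 7 rac-(1H-indol-2-yl)(1-tosyl-1H-indol-3-yl)methanol, via lithium indole-1-carboxylate 4 (not isolated), via lithium 2-lithioindole-1-carboxylate 5 (not isolated), via dilithium alkoxide carboxylate 6 (not isolated)
Conditions: n-BuLi, THF, −78 °C; CO2 (g); evaporate, THF; t-BuLi, −78 °C; then 2, −78 °C to rt; sat. aq NH4Cl
Reagents that add atoms: none
Why: Katritzky's CO2-protected C2-lithiation of indole followed by 1,2-addition to the aldehyde should work because the lithium carbamate directs tert-butyllithium to C2, the aryllithium adds to the aldehyde faster than it attacks the sulfonamide at −78 °C, and the N-carboxylic acid loses CO2 on mild aqueous work-up; the carbinol centre is left racemic on purpose because it is erased on ionisation.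

**Step 3**
Reactants: 8 (E)-but-2-enal
Product: 9 (E)-1-(tert-butyldimethylsilyloxy)buta-1,3-diene
Conditions: TBSOTf, Et3N, Et2O, 0 °C to rt; distil
Reagents that add atoms: tert-butyldimethylsilyl trifluoromethanesulfonate, CC(C)(C)[Si](C)(C)OS(=O)(=O)C(F)(F)F
Why: Silyl dienol ether formation (O-silylation of the enal, then γ-deprotonation by triethylamine) should give mainly the E enol ether from the s-trans enal, and the tert-butyldimethylsilyl group is chosen over trimethylsilyl so that the ether survives the acid catalyst, the water released in step 4 and all later steps.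

**Step 4**
Reactants: 7 rac-(1H-indol-2-yl)(1-tosyl-1H-indol-3-yl)methanol; 9 (E)-1-(tert-butyldimethylsilyloxy)buta-1,3-diene
Product: 12 (6S,7R)-7-(tert-butyldimethylsilyloxy)-6-(1-tosyl-1H-indol-3-yl)-5,6,7,10-tetrahydrocyclohepta[b]indole (cis), via azaallyl cation 10 (not isolated), via oxocarbenium adduct 11 (not isolated)
Conditions: TRIP (10 mol%) of the handedness that delivers (6S,7R)-12, 9 (3 equiv), 4 Å MS, toluene (dilute), −40 to −20 °C
Reagents that add atoms: none
Why: The acid should ionise 7 to cation 10, a 2-azaallyl cation of ring A with electrophilic termini C1' and C3, held by the chiral phosphate through N–H; the CH2 terminus of 9 then adds to C3 to give the 2-alkylideneindoline/silyloxocarbenium 11, the enamine carbon C1' adds to the oxocarbenium carbon, and loss of the C3 proton restores the indole. The closest known reaction type is the phosphoric-acid-catalysed stepwise (4+3) cycloaddition of indolylmethanol cations with 1-heteroatom-substituted dienes to cyclohepta[b]indoles, combined with the known C3-electrophilic behaviour of 2-indolylmethanols; the pairing of termini needed here is an extrapolation within that class and has to be confirmed on the product by HMBC and NOE. The seven-membered ring closes by a 7-(enolendo)-exo-trig addition of C1' to the C=O+ carbon, the same 1,2-mode by which heteroatom-stabilised allyl cations close in the known cases, in competition with five-ring closure at the β-carbon. C6 and C7 are both created in this closure: their cis relation is expected from a compact ion-paired transition state that retains the s-cis E-dienol ether with the silyloxy group outward, and the absolute sense from the phosphate that bridges N–H and the oxocarbenium, the racemic carbinol converging because its stereocentre is lost in planar 10. The step needs CH2-to-C3 regiochemistry and seven- over five-ring closure: C1' is screened by the sulfonylated ring B and the N–H-bound phosphate whereas C3 is an open CH, the tosyl group stops ring B from donating charge or reacting at its C2, and the robust tert-butyldimethylsilyl group keeps the oxocarbenium alive until C1' closes on its most electrophilic carbon.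

**Step 5**
Reactants: 12 (6S,7R)-7-(tert-butyldimethylsilyloxy)-6-(1-tosyl-1H-indol-3-yl)-5,6,7,10-tetrahydrocyclohepta[b]indole
Product: 13 tert-butyl (6S,7R)-7-(tert-butyldimethylsilyloxy)-6-(1-tosyl-1H-indol-3-yl)-7,10-dihydrocyclohepta[b]indole-5(6H)-carboxylate
Conditions: Boc2O, DMAP (cat.), MeCN, rt
Reagents that add atoms: di-tert-butyl dicarbonate, CC(C)(C)OC(=O)OC(=O)OC(C)(C)C
Why: DMAP-catalysed N-acylation of the indole with Boc anhydride (carbamate formation) should proceed even next to the C6 substituent and turns the ring A 2,3-bond into an electron-poor enecarbamate that osmium tetroxide and periodate leave alone.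

**Step 6**
Reactants: 13 tert-butyl (6S,7R)-7-(tert-butyldimethylsilyloxy)-6-(1-tosyl-1H-indol-3-yl)-7,10-dihydrocyclohepta[b]indole-5(6H)-carboxylate
Product: 16 tert-butyl 2-[(1S,2S)-2-(tert-butyldimethylsilyloxy)-3-hydroxy-1-(1-tosyl-1H-indol-3-yl)propyl]-3-(2-hydroxyethyl)-1H-indole-1-carboxylate, via cis-diol 14 (not isolated), via dialdehyde 15 (not isolated)
Conditions: OsO4 (cat.), NaIO4, 2,6-lutidine, dioxane/H2O, rt; then NaBH4, MeOH, 0 °C
Reagents that add atoms: osmium tetroxide, O=[Os](=O)(=O)=O; sodium periodate, [Na+].[O-][I](=O)(=O)=O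
Why: Lemieux–Johnson oxidation (osmylation of the only isolated alkene, periodate fission of the glycol, 2,6-lutidine buffer) followed by sodium borohydride reduction of both aldehydes should convert the ring alkene into the two primary alcohols without touching C1' or C2', the α-silyloxy aldehyde being reduced before it can enolise.

**Step 7**
Reactants: 16 tert-butyl 2-[(1S,2S)-2-(tert-butyldimethylsilyloxy)-3-hydroxy-1-(1-tosyl-1H-indol-3-yl)propyl]-3-(2-hydroxyethyl)-1H-indole-1-carboxylate
Product: 17 colletotryptin B [(2S,3S)-3-[3-(2-hydroxyethyl)-1H-indol-2-yl]-3-(1H-indol-3-yl)propane-1,2-diol]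
Conditions: TBAF (excess, 1 M), THF, 65 °C, degassed; aq NH4Cl
Reagents that add atoms: none
Why: Fluoride-mediated global deprotection should work because hot TBAF in THF is known to cleave silyl ethers, indole N-sulfonyl groups (attack at sulfur) and indole N-Boc groups (attack at the carbonyl), and neither stereocentre carries an acidic hydrogen or a leaving group, so the configuration set in step 4 is retained.

**Compound list**
1 | 1H-indole-3-carbaldehyde | O=Cc1c[nH]c2ccccc12 | starting material
2 | 1-tosyl-1H-indole-3-carbaldehyde | O=Cc1cn(S(=O)(=O)c2ccc(C)cc2)c2ccccc12 | intermediate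
3 | 1H-indole | c1ccc2[nH]ccc2c1 | starting material
4 | lithium indole-1-carboxylate | [Li+].[O-]C(=O)n1ccc2ccccc12 | intermediate
5 | lithium 2-lithioindole-1-carboxylate | [Li+].[O-]C(=O)n1c([Li])cc2ccccc12 | intermediate
6 | dilithium alkoxide carboxylate of 2-[hydroxy(1-tosylindol-3-yl)methyl]indole-1-carboxylic acid (racemic) | [Li+].[Li+].[O-]C(=O)n1c(C([O-])c2cn(S(=O)(=O)c3ccc(C)cc3)c3ccccc23)cc2ccccc12 | intermediate
7 | rac-(1H-indol-2-yl)(1-tosyl-1H-indol-3-yl)methanol | OC(c1cc2ccccc2[nH]1)c1cn(S(=O)(=O)c2ccc(C)cc2)c2ccccc12 | intermediate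
8 | (E)-but-2-enal (crotonaldehyde) | C/C=C/C=O | starting material
9 | (E)-1-(tert-butyldimethylsilyloxy)buta-1,3-diene | C=C/C=C/O[Si](C)(C)C(C)(C)C | intermediate
10 | (1H-indol-2-yl)(1-tosylindol-3-yl)methylium, charge shared by C1' and C3 of ring A, phosphate counter-ion | [CH+](c1cc2ccccc2[nH]1)c1cn(S(=O)(=O)c2ccc(C)cc2)c2ccccc12 | intermediate
11 | O-silyl oxocarbenium of (Z)-4-{2-[(1-tosylindol-3-yl)methylidene]indolin-3-yl}but-2-enal (C3 and exocyclic alkene configuration not defined) | CC(C)(C)[Si](C)(C)[O+]=C/C=C\CC1C(=Cc2cn(S(=O)(=O)c3ccc(C)cc3)c3ccccc23)Nc2ccccc12 | intermediate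
12 | (6S,7R)-7-(tert-butyldimethylsilyloxy)-6-(1-tosyl-1H-indol-3-yl)-5,6,7,10-tetrahydrocyclohepta[b]indole (cis) | C1C=C[C@@H](O[Si](C)(C)C(C)(C)C)[C@@H](c2cn(S(=O)(=O)c3ccc(C)cc3)c3ccccc23)c2[nH]c3ccccc3c12 | intermediate
13 | tert-butyl (6S,7R)-7-(tert-butyldimethylsilyloxy)-6-(1-tosyl-1H-indol-3-yl)-7,10-dihydrocyclohepta[b]indole-5(6H)-carboxylate | C1C=C[C@@H](O[Si](C)(C)C(C)(C)C)[C@@H](c2cn(S(=O)(=O)c3ccc(C)cc3)c3ccccc23)c2n(C(=O)OC(C)(C)C)c3ccccc3c12 | intermediate
14 | cis-8,9-diol of 13 (C6 and C7 as in 13; C8/C9 configuration immaterial) | C1C(O)C(O)[C@@H](O[Si](C)(C)C(C)(C)C)[C@@H](c2cn(S(=O)(=O)c3ccc(C)cc3)c3ccccc23)c2n(C(=O)OC(C)(C)C)c3ccccc3c12 | intermediate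
15 | tert-butyl 2-[(1S,2S)-2-(tert-butyldimethylsilyloxy)-3-oxo-1-(1-tosyl-1H-indol-3-yl)propyl]-3-(2-oxoethyl)-1H-indole-1-carboxylate | O=CCc1c([C@H](c2cn(S(=O)(=O)c3ccc(C)cc3)c3ccccc23)[C@H](O[Si](C)(C)C(C)(C)C)C=O)n(C(=O)OC(C)(C)C)c2ccccc12 | intermediate
16 | tert-butyl 2-[(1S,2S)-2-(tert-butyldimethylsilyloxy)-3-hydroxy-1-(1-tosyl-1H-indol-3-yl)propyl]-3-(2-hydroxyethyl)-1H-indole-1-carboxylate | OCCc1c([C@H](c2cn(S(=O)(=O)c3ccc(C)cc3)c3ccccc23)[C@H](O[Si](C)(C)C(C)(C)C)CO)n(C(=O)OC(C)(C)C)c2ccccc12 | intermediate
17 | colletotryptin B, (2S,3S)-3-[3-(2-hydroxyethyl)-1H-indol-2-yl]-3-(1H-indol-3-yl)propane-1,2-diol | OCCc1c([C@H](c2c[nH]c3ccccc23)[C@H](O)CO)[nH]c2ccccc12 | target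

**Count**
Total step count: 7.
Longest linear sequence: 6 steps (steps 1, 2, 4, 5, 6, 7; compounds 1 → 2 → 7 → 12 → 13 → 16 → 17); step 3 is a one-step side branch.

**Steps most likely to fail**

1. Step 4. The diene CH2 terminus may add to C1' instead of C3, giving the regioisomeric ring. The first adduct may also be intercepted by desilylation to an open-chain enal or by five-ring closure. Facial and cis/trans control in the ring closure may be weak.
Fallback (known chemistry, sets out from 3, comes back at 17): indole 3 would be condensed with commercial (R)-2,3-O-isopropylideneglyceraldehyde and p-toluenesulfinic acid (cat. TsOH, EtOAc, rt) to the bench-stable sulfonylindole 3-{[(4R)-2,2-dimethyl-1,3-dioxolan-4-yl](tosyl)methyl}-1H-indole F1; either epimer at the sulfonyl carbon serves. Commercial tryptophol would be silylated (TBSCl, imidazole, DMF) to 3-[2-(tert-butyldimethylsilyloxy)ethyl]-1H-indole F2. Sc(OTf)3 (cat., CH2Cl2, −20 °C) would expel sulfinate from F1, and the 3-alkylideneindoleninium would be trapped at C2 of F2. This Friedel–Crafts alkylation of a 3-substituted indole is the established way to unsymmetrical 2,3'-bis(indolyl)methanes and would give 3-[2-(tert-butyldimethylsilyloxy)ethyl]-2-{(S)-[(4S)-2,2-dimethyl-1,3-dioxolan-4-yl](1H-indol-3-yl)methyl}-1H-indole F3. C2' is bought with the aldehyde; C1' would arise by Felkin–Anh 1,2-induction (attack anti to the dioxolane C–O bond), which models as the required 1'S isomer, but the ratio would have to be established. AcOH/H2O/THF at 40 °C would then remove acetonide and silyl ether to give 17.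

2. Step 6. Osmium or periodate may over-oxidise the indole 2,3-bonds, and the dialdehyde may undergo aldol reaction or epimerise at C2' before it is reduced.
Fallback (sets out from 13, comes back at 16): ozone in CH2Cl2 at −78 °C, with Sudan Red 7B as end-point indicator, would convert the ring alkene into the secondary ozonide (1,2,4-trioxolane) of 13 F4. This would be reduced in the same flask with NaBH4/MeOH (−78 °C to rt) to 16. Criegee ozonolysis with a hydride quench replaces osmylation and periodate altogether, and no free dialdehyde is ever warmed.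

3. Step 7. Sulfonamide cleavage by fluoride may be incomplete, or the carbamate may migrate to a neighbouring alkoxide under hot basic conditions.
Fallback (sets out from 16, comes back at 17): Cs2CO3 in MeOH/THF at 60 °C would remove the sulfonyl group and the carbamate by methanolysis. The silyl ether stays and keeps the C2' oxygen from accepting the Boc group, giving 2-[(1S,2S)-2-(tert-butyldimethylsilyloxy)-3-hydroxy-1-(1H-indol-3-yl)propyl]-3-(2-hydroxyethyl)-1H-indole F5. TBAF in THF at 0 °C to rt (or HF·pyridine) would then remove the silyl group to give 17.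

**Further compounds**
F1 | step 4 | 3-{[(4R)-2,2-dimethyl-1,3-dioxolan-4-yl](tosyl)methyl}-1H-indole (epimers at the sulfonyl carbon) | CC1(C)OC[C@H](C(c2c[nH]c3ccccc23)S(=O)(=O)c2ccc(C)cc2)O1
F2 | step 4 | 3-[2-(tert-butyldimethylsilyloxy)ethyl]-1H-indole | CC(C)(C)[Si](C)(C)OCCc1c[nH]c2ccccc12
F3 | step 4 | 3-[2-(tert-butyldimethylsilyloxy)ethyl]-2-{(S)-[(4S)-2,2-dimethyl-1,3-dioxolan-4-yl](1H-indol-3-yl)methyl}-1H-indole | CC(C)(C)[Si](C)(C)OCCc1c([C@H](c2c[nH]c3ccccc23)[C@H]2COC(C)(C)O2)[nH]c2ccccc12
F4 | step 6 | secondary ozonide (1,2,4-trioxolane) of 13 | C1C2OC(OO2)[C@@H](O[Si](C)(C)C(C)(C)C)[C@@H](c2cn(S(=O)(=O)c3ccc(C)cc3)c3ccccc23)c2n(C(=O)OC(C)(C)C)c3ccccc3c12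
F5 | step 7 | 2-[(1S,2S)-2-(tert-butyldimethylsilyloxy)-3-hydroxy-1-(1H-indol-3-yl)propyl]-3-(2-hydroxyethyl)-1H-indole | OCCc1c([C@H](c2c[nH]c3ccccc23)[C@H](O[Si](C)(C)C(C)(C)C)CO)[nH]c2ccccc12
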